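**Strategy.** Everything rests on closing ring C across a preformed ring D. The C8–C9 bond is made by an intramolecular Hosomi–Sakurai conjugate allylation: the C16 carbonyl makes C8 the β-carbon of a cyclopentenone, and the C13 carbinol carbon carries the C12–C11–C9 chain as an allylsilane. In one operation this should create the quaternary C8, the bicyclo[3.2.1]octane of rings C and D with the C13 and 12α oxygens in place, and a C9 vinyl group that becomes C10 and C5. The precursor is a monocyclic cyclopentenone made from 5-methylfurfural. Ring B then closes by aldol condensation; ring A and the lactone are annulated last.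

Key step: step 9

Remark: gibberellane numbering is used throughout (C8 = quaternary carbon shared by rings B, C and D; C9 = CH shared by rings B and C); the target is read as the 3β,12α,13-trihydroxy 19,10-lactone 7-acid (12α-hydroxy-GA1).

**Step 1**
Reactants: 1 5-methylfurfural; 2 allylboronic acid pinacol ester
Product: 3 (S)-1-(5-methylfuran-2-yl)but-3-en-1-ol
Conditions: (S)-TRIP [(S)-3,3'-bis(2,4,6-triisopropylphenyl)-1,1'-binaphthyl-2,2'-diyl hydrogen phosphate] (5 mol %), toluene, −30 °C; aqueous work-up
Reagents that add atoms: none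
Why: Chiral phosphoric acid-catalysed allylboration through a closed chair transition state should deliver the allyl group to the si face of the aldehyde and set C12 as S (the later 12α-oxygen).

**Step 2**
Reactants: 3 (S)-1-(5-methylfuran-2-yl)but-3-en-1-ol
Product: 4 tert-butyldimethylsilyl ether of 3
Conditions: t-BuMe2SiCl, imidazole, DMF, rt
Reagents that add atoms: tert-butyldimethylsilyl chloride, CC(C)(C)[Si](C)(C)Cl
Why: Standard silylation; a free furyl carbinol would divert the next oxidation into an Achmatowicz rearrangement.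

**Step 3**
Reactants: 4 silyl ether
Product: 5 (3Z,6S)-6-(tert-butyldimethylsilyloxy)nona-3,8-diene-2,5-dione
Conditions: 3-ClC6H4CO3H (1.05 equiv), NaHCO3, CH2Cl2, 0 °C
Reagents that add atoms: 3-chloroperbenzoic acid, OOC(=O)c1cccc(Cl)c1
Why: Peracid oxidation of a 2,5-dialkylfuran (epoxidation, ring opening) gives the cis-enedione, and the electron-rich furan should react well before the terminal alkene.

**Step 4**
Reactants: 5 cis-enedione
Product: 6 (4S)-4-[(1S)-1-(tert-butyldimethylsilyloxy)but-3-enyl]-4-hydroxycyclopent-2-en-1-one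
Conditions: Na2CO3, THF/H2O, 0 °C to rt
Reagents that add atoms: none
Why: Intramolecular aldol addition (5-exo) of the methyl ketone enolate to the C13 ketone closes ring D, and Felkin–Anh control by C12 (nucleophile anti to the bulky, non-chelating silyloxy group) should set the C13 carbinol anti to the 12-oxygen, the mild base being chosen to limit epimerisation at C12.

**Step 5**
Reactants: 6 hydroxy enone
Product: 7 triethylsilyl ether of 6
Conditions: Et3SiOTf, 2,6-lutidine, CH2Cl2, −78 to 0 °C
Reagents that add atoms: triethylsilyl trifluoromethanesulfonate, CC[Si](CC)(CC)OS(=O)(=O)C(F)(F)F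
Why: Silylation of the tertiary alcohol blocks retro-aldol cleavage and later acylation; C13 is untouched.

**Step 6**
Reactants: 7 bis-silyl enone; 8 2-(trimethylsilyl)ethyl acetate
Product: 9 tertiary allylic alcohol (C8 carbinol, both epimers)
Conditions: LiN(i-Pr)2, 8, THF, −78 °C; then 7; NH4Cl quench
Reagents that add atoms: none
Why: Kinetic 1,2-addition of the lithium ester enolate to the enone carbonyl (C8) is favoured because the β-carbon C16 is flanked by the quaternary C13; the new carbinol configuration is lost in the next step.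

**Step 7**
Reactants: 9 tertiary allylic alcohol
Product: 10 ring-D enone, 2-(trimethylsilyl)ethyl 2-[(4R)-4-[(1S)-1-(tert-butyldimethylsilyloxy)but-3-enyl]-3-oxo-4-(triethylsilyloxy)cyclopent-1-enyl]acetate
Conditions: pyridinium chlorochromate [C5H5NH][CrO3Cl], NaOAc, 4 Å molecular sieves, CH2Cl2, rt
Reagents that add atoms: none
Why: Babler–Dauben oxidative transposition (chromate ester, [3,3] shift, oxidation) moves the oxygen to C16 and leaves the acetate arm on the enone β-carbon C8, the acceptor needed for the key step.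

**Step 8**
Reactants: 10 ring-D enone; 11 allyltrimethylsilane
Product: 12 allylsilane enone (E drawn, E/Z mixture usable)
Conditions: second-generation Grubbs catalyst (5 mol %), 11 (5 equiv), CH2Cl2, 40 °C
Reagents that add atoms: none
Why: Olefin cross-metathesis of the terminal alkene with excess allylsilane installs the allylsilane whose γ-carbon is C9; the trisubstituted enone alkene is not a metathesis substrate and the alkene geometry is immaterial.

**Step 9 (key step)**
Reactants: 12 allylsilane enone
Product: 13 bicyclo[3.2.1]octan-6-one (rings C and D): CH2CO2CH2CH2SiMe3 on bridgehead C8, equatorial vinyl on C9 (9-epimer), axial 12α-OTBS, 13-OTES, C16 ketone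
Conditions: EtAlCl2 (1.5 equiv), CH2Cl2, −78 to −20 °C; aqueous NaHCO3
Reagents that add atoms: none
Why: EtAlCl2 binds the C16 carbonyl and the allylsilane adds through its γ-carbon (C9) to the enone β-carbon C8 in an anti SE2' sense, the β-silyl cation collapsing to the C10=C5 vinyl group and the aluminium enolate giving the C16 ketone on work-up; EtAlCl2 also scavenges protons that would cause protodesilylation. The closest known reaction type is the intramolecular Hosomi–Sakurai conjugate allylation of β,β-disubstituted cycloalkenones, which is established for quaternary centres. Ring C closes in a 6-exo-trig mode as a three-carbon bridge between C13 and C8 of ring D, giving the bicyclo[3.2.1]octanone. The configuration of C8 is dictated by C13, because the tether can only reach the enone face on which it is attached. C9 should form in a chair-like transition state with the vinyl group equatorial, away from the axial 12α-silyloxy group, that is as the 9-epimer; this is harmless because C9 becomes epimerisable next to the C10 ketone and is corrected in step 13. The selectivity needed is 1,4- over 1,2-addition to the C16 carbonyl, which Lewis acid activation of the enone is expected to secure.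

**Step 10**
Reactants: 13 bicyclic ketone; 14 methyltriphenylphosphonium bromide
Product: 15 16-methylene compound
Conditions: 14 (4 equiv), KOt-Bu, THF, 0 °C to reflux
Reagents that add atoms: none
Why: Wittig methylenation of the only ketone gives the C16 exocyclic methylene; excess ylide overcomes the hindrance of the carbonyl next to the bridgehead.

**Step 11**
Reactants: 15 16-methylene compound
Product: 16 α-hydroxy ester (C6 carbinol, both epimers)
Conditions: LiN(i-Pr)2, THF, −78 °C; then 2-(phenylsulfonyl)-3-phenyloxaziridine; NH4Cl quench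
Reagents that add atoms: 2-(phenylsulfonyl)-3-phenyloxaziridine, O=S(=O)(c1ccccc1)N1OC1c1ccccc1
Why: Deprotonation of the only acidic site (ester α-CH2, C6) and electrophilic hydroxylation of the enolate gives the α-hydroxy ester; the C6 configuration is irrelevant because it is oxidised in step 13.

**Step 12**
Reactants: 16 α-hydroxy ester
Product: 17 methyl ketone (C10 carbonyl, C5 methyl)
Conditions: PdCl2 (10 mol %), CuCl, O2 (1 atm), DMF/H2O, rt
Reagents that add atoms: water, O
Why: Tsuji–Wacker oxidation converts the monosubstituted vinyl group into the methyl ketone with Markovnikov selectivity, whereas the 1,1-disubstituted exocyclic alkene is a poor substrate.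

**Step 13**
Reactants: 17 methyl ketone
Product: 19 tricyclic enone ester (rings B, C and D; natural 9β-H), via α-keto ester 18 (not isolated)
Conditions: Dess–Martin periodinane, CH2Cl2, rt; then DBU, toluene, 60 °C
Reagents that add atoms: none
Why: Oxidation gives the α-keto ester, whose very electrophilic C6 ketone is attacked by the C5 methyl ketone enolate (5-exo aldol) and dehydrated by an E1cB path, while C9 equilibrates through the ketone enolate so that only the cis-fused enone, in which the nearly planar five-membered ring is far less strained, should accumulate, which sets the natural C9 configuration.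

**Step 14**
Reactants: 19 tricyclic enone ester; 20 3-bromo-1,1-dimethoxypropane; 21 propionic anhydride
Product: 23 tertiary allylic propionate (C10: O-propionyl α, acetal chain β), via cerium alkoxide 22 (not isolated)
Conditions: 20, Mg, THF; CeCl3, THF, −78 °C; then 19; then 21, DMAP, −78 to 0 °C
Reagents that add atoms: none
Why: Organocerium 1,2-addition to the cyclopentenone carbonyl from the convex β-face (anti to ring C and the axial 12α-silyloxy group) should set C10 with its oxygen α, and the tertiary alkoxide is acylated in the same flask.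

**Step 15**
Reactants: 23 tertiary allylic propionate
Product: 24 γ-lactone (19,10-lactone; C4 epimers)
Conditions: KN(SiMe3)2, THF, −78 to 0 °C; NH4Cl quench
Reagents that add atoms: none
Why: Intramolecular Michael addition (5-exo-trig) of the propionate enolate, tethered through the α-oxygen on C10, to C5 of the unsaturated ester builds the γ-lactone and necessarily sets H-5 β, and C6 is expected to settle on protonation and equilibration with the ester trans to the new C4–C5 bond (6β).

**Step 16**
Reactants: 24 γ-lactone
Product: 25 lactone aldehyde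
Conditions: LiBF4, MeCN/H2O, rt
Reagents that add atoms: water, O
Why: Mild Lewis-acid hydrolysis of the dimethyl acetal frees the C3 aldehyde without touching the silyl ethers or the exocyclic alkene.

**Step 17**
Reactants: 25 lactone aldehyde
Product: 26 fully protected target (3β-OH free, 12-OTBS, 13-OTES, 2-(trimethylsilyl)ethyl ester)
Conditions: KN(SiMe3)2, 18-crown-6, THF, −78 °C; AcOH quench at −78 °C
Reagents that add atoms: none
Why: Intramolecular aldol addition of the lactone enolate (C4) to the C3 aldehyde closes ring A, C4 being forced to the configuration of the bridged lactone (methyl β), and an open transition state with the aldehyde oxygen anti to the enolate oxygen, favoured for the crown-ether-sequestered potassium enolate, should place the new hydroxyl axial (3β), the cold quench avoiding retro-aldol epimerisation.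

**Step 18**
Reactants: 26 fully protected target
Product: 27 target
Conditions: Bu4NF, AcOH, THF, 0 to 40 °C; dilute acid work-up
Reagents that add atoms: none
Why: Fluoride cleaves both silyl ethers and fragments the 2-(trimethylsilyl)ethyl ester (loss of ethylene), the acetic acid buffer suppressing base-induced retro-aldol epimerisation at C3; no stereocentre is touched.

**Compound list**

1 | 5-methylfuran-2-carbaldehyde | Cc1ccc(C=O)o1 | starting material
2 | 2-allyl-4,4,5,5-tetramethyl-1,3,2-dioxaborolane | C=CCB1OC(C)(C)C(C)(C)O1 | starting material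
3 | (S)-1-(5-methylfuran-2-yl)but-3-en-1-ol | C=CC[C@H](O)c1ccc(C)o1 | intermediate
4 | (S)-tert-butyldimethyl{[1-(5-methylfuran-2-yl)but-3-en-1-yl]oxy}silane | C=CC[C@H](O[Si](C)(C)C(C)(C)C)c1ccc(C)o1 | intermediate
5 | (3Z,6S)-6-(tert-butyldimethylsilyloxy)nona-3,8-diene-2,5-dione | C=CC[C@H](O[Si](C)(C)C(C)(C)C)C(=O)/C=C\C(C)=O | intermediate
6 | (4S)-4-[(1S)-1-(tert-butyldimethylsilyloxy)but-3-enyl]-4-hydroxycyclopent-2-en-1-one | O=C1C=C[C@](O)([C@H](CC=C)O[Si](C)(C)C(C)(C)C)C1 | intermediate
7 | (4S)-4-[(1S)-1-(tert-butyldimethylsilyloxy)but-3-enyl]-4-(triethylsilyloxy)cyclopent-2-en-1-one | O=C1C=C[C@](O[Si](CC)(CC)CC)([C@H](CC=C)O[Si](C)(C)C(C)(C)C)C1 | intermediate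
8 | 2-(trimethylsilyl)ethyl acetate | CC(=O)OCC[Si](C)(C)C | starting material
9 | 2-(trimethylsilyl)ethyl 2-[(4S)-4-[(1S)-1-(tert-butyldimethylsilyloxy)but-3-enyl]-1-hydroxy-4-(triethylsilyloxy)cyclopent-2-enyl]acetate (C8 carbinol epimers) | C[Si](C)(C)CCOC(=O)CC1(O)C=C[C@](O[Si](CC)(CC)CC)([C@H](CC=C)O[Si](C)(C)C(C)(C)C)C1 | intermediate
10 | 2-(trimethylsilyl)ethyl 2-[(4R)-4-[(1S)-1-(tert-butyldimethylsilyloxy)but-3-enyl]-3-oxo-4-(triethylsilyloxy)cyclopent-1-enyl]acetate | O=C1C=C(CC(=O)OCC[Si](C)(C)C)C[C@@]1(O[Si](CC)(CC)CC)[C@H](CC=C)O[Si](C)(C)C(C)(C)C | intermediate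
11 | allyltrimethylsilane | C=CC[Si](C)(C)C | starting material
12 | 2-(trimethylsilyl)ethyl 2-[(4R)-4-[(1S,3E)-1-(tert-butyldimethylsilyloxy)-5-(trimethylsilyl)pent-3-enyl]-3-oxo-4-(triethylsilyloxy)cyclopent-1-enyl]acetate | O=C1C=C(CC(=O)OCC[Si](C)(C)C)C[C@@]1(O[Si](CC)(CC)CC)[C@H](C/C=C/C[Si](C)(C)C)O[Si](C)(C)C(C)(C)C | intermediate
13 | C/D ketone: bicyclo[3.2.1]octan-6-one with CH2CO2CH2CH2SiMe3 on bridgehead C8, equatorial vinyl on C9 (9-epimer), axial 12α-OTBS, 13-OTES on the other bridgehead | O=C1C[C@]2(CC(=O)OCC[Si](C)(C)C)C[C@@]1(O[Si](CC)(CC)CC)[C@@H](O[Si](C)(C)C(C)(C)C)C[C@@H]2C=C | intermediate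
14 | methyltriphenylphosphonium bromide | C[P+](c1ccccc1)(c1ccccc1)c1ccccc1.[Br-] | starting material
15 | 16-methylene analogue of 13 (C16=C17 exocyclic alkene, 9-vinyl) | C=C1C[C@]2(CC(=O)OCC[Si](C)(C)C)C[C@@]1(O[Si](CC)(CC)CC)[C@@H](O[Si](C)(C)C(C)(C)C)C[C@@H]2C=C | intermediate
16 | α-hydroxy ester: 15 hydroxylated at C6 (both C6 epimers) | C=C1C[C@]2(C(O)C(=O)OCC[Si](C)(C)C)C[C@@]1(O[Si](CC)(CC)CC)[C@@H](O[Si](C)(C)C(C)(C)C)C[C@@H]2C=C | intermediate
17 | methyl ketone: 16 with acetyl (C10, C5) in place of vinyl on C9 | C=C1C[C@]2(C(O)C(=O)OCC[Si](C)(C)C)C[C@@]1(O[Si](CC)(CC)CC)[C@@H](O[Si](C)(C)C(C)(C)C)C[C@@H]2C(C)=O | intermediate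
18 | α-keto ester: 17 with C6 ketone | C=C1C[C@]2(C(=O)C(=O)OCC[Si](C)(C)C)C[C@@]1(O[Si](CC)(CC)CC)[C@@H](O[Si](C)(C)C(C)(C)C)C[C@@H]2C(C)=O | intermediate
19 | B/C/D enone ester: ring B cyclopentenone (C10 ketone, C5=C6, ester on C6), cis-fused to ring C (9β-H), 12α-OTBS, 13-OTES, 16-methylene | C=C1C[C@]23C[C@@]1(O[Si](CC)(CC)CC)[C@@H](O[Si](C)(C)C(C)(C)C)C[C@H]2C(=O)C=C3C(=O)OCC[Si](C)(C)C | intermediate
20 | 3-bromo-1,1-dimethoxypropane | COC(CCBr)OC | starting material
21 | propionic anhydride | CCC(=O)OC(=O)CC | starting material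
22 | dichlorocerium alkoxide of the C10 tertiary alcohol (C10: O α, 3,3-dimethoxypropyl β) | C=C1C[C@]23C[C@@]1(O[Si](CC)(CC)CC)[C@@H](O[Si](C)(C)C(C)(C)C)C[C@H]2[C@@](CCC(OC)OC)(O[Ce](Cl)Cl)C=C3C(=O)OCC[Si](C)(C)C | intermediate
23 | C10 propionate (10α-O-propionyl, 10β-(3,3-dimethoxypropyl)) of the B/C/D enoate | C=C1C[C@]23C[C@@]1(O[Si](CC)(CC)CC)[C@@H](O[Si](C)(C)C(C)(C)C)C[C@H]2[C@@](CCC(OC)OC)(OC(=O)CC)C=C3C(=O)OCC[Si](C)(C)C | intermediate
24 | 19,10-γ-lactone with H-5β, 6β-ester, C4 bearing H and methyl (both C4 epimers), acetal side chain on C10 | C=C1C[C@]23C[C@@]1(O[Si](CC)(CC)CC)[C@@H](O[Si](C)(C)C(C)(C)C)C[C@H]2[C@@]1(CCC(OC)OC)OC(=O)C(C)[C@H]1[C@@H]3C(=O)OCC[Si](C)(C)C | intermediate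
25 | lactone aldehyde: 24 with the acetal hydrolysed to the C3 aldehyde | C=C1C[C@]23C[C@@]1(O[Si](CC)(CC)CC)[C@@H](O[Si](C)(C)C(C)(C)C)C[C@H]2[C@@]1(CCC=O)OC(=O)C(C)[C@H]1[C@@H]3C(=O)OCC[Si](C)(C)C | intermediate
26 | protected target: 12-O-TBS, 13-O-TES, 2-(trimethylsilyl)ethyl 7-ester of 12α-hydroxy-GA1 | C=C1C[C@]23C[C@@]1(O[Si](CC)(CC)CC)[C@@H](O[Si](C)(C)C(C)(C)C)C[C@H]2[C@@]12CC[C@H](O)[C@@](C)(C(=O)O1)[C@H]2[C@@H]3C(=O)OCC[Si](C)(C)C | intermediate
27 | 12α-hydroxy-GA1 (3β,12α,13-trihydroxy 19,10-lactone 7-acid) | C=C1C[C@]23C[C@@]1(O)[C@@H](O)C[C@H]2[C@@]12CC[C@H](O)[C@@](C)(C(=O)O1)[C@H]2[C@@H]3C(=O)O | target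

**Step count.** 18 steps in total; the longest linear sequence is 18 steps (from 5-methylfurfural).

**Steps most likely to fail**

Step 9. The allylsilane may add 1,2 to the C16 carbonyl (five-membered ring closure) or lose silicon by protodesilylation before the hindered quaternary centre forms. The fallback sets out from compound 10. Hydroboration of the terminal alkene (9-borabicyclo[3.3.1]nonane, THF; NaBO3) should give primary alcohol F1, and Dess–Martin oxidation should give aldehyde F2. An amine-catalysed intramolecular Michael addition (pyrrolidine, AcOH, CH2Cl2) would then proceed through the C9 enamine: aldol addition to C16 is reversible, whereas 6-exo conjugate addition to C8 is not, so keto aldehyde F3 should result. Aldehyde-selective Wittig methylenation (Ph3P=CH2, 1 equiv, THF, −78 °C) returns to compound 13.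

Step 13. C9 may fail to equilibrate, or the trans-fused enone may persist because of the axial 12α-silyloxy group. The fallback sets out from compound 17. HF·pyridine (THF) removes both silyl ethers to give diol F4. DBU equilibration should then trap the axial-acetyl C9 epimer as bridged hemiketal F5, because the 12α-hydroxyl can add to the C10 ketone only in the natural C9 configuration. Dess–Martin oxidation followed by DBU gives enone diol F6. t-BuMe2SiCl/imidazole silylates the secondary 12α-hydroxyl to give silyl ether F7, and Et3SiOTf/2,6-lutidine silylates the tertiary 13-hydroxyl, which returns to compound 19.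

Step 17. Facial selectivity at C3 may be poor, or retro-aldol equilibration may drift toward the equatorial 3α-alcohol. The fallback sets out from compound 26 obtained as a C3 epimer mixture. Dess–Martin oxidation gives 3-ketone F8, and reduction with the bulky hydride KBH(s-Bu)3 (THF, −78 °C), expected to approach C3 equatorially and give the axial 3β-alcohol, returns to compound 26.

**Further compounds**

F1 | step 9 | primary alcohol from hydroboration of 10 (4-hydroxybutyl chain, C10–OH) | O=C1C=C(CC(=O)OCC[Si](C)(C)C)C[C@@]1(O[Si](CC)(CC)CC)[C@H](CCCO)O[Si](C)(C)C(C)(C)C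
F2 | step 9 | aldehyde from F1 (C10 aldehyde) | O=C1C=C(CC(=O)OCC[Si](C)(C)C)C[C@@]1(O[Si](CC)(CC)CC)[C@H](CCC=O)O[Si](C)(C)C(C)(C)C
F3 | step 9 | bicyclic keto aldehyde (formyl on C9, equatorial) | O=C1C[C@]2(CC(=O)OCC[Si](C)(C)C)C[C@@]1(O[Si](CC)(CC)CC)[C@@H](O[Si](C)(C)C(C)(C)C)C[C@@H]2C=O
F4 | step 13 | 12,13-diol methyl ketone from 17 | C=C1C[C@]2(C(O)C(=O)OCC[Si](C)(C)C)C[C@@]1(O)[C@@H](O)C[C@@H]2C(C)=O
F5 | step 13 | bridged hemiketal (12α-O to C10, natural C9) | C=C1C[C@]2(C(O)C(=O)OCC[Si](C)(C)C)C[C@@]1(O)[C@@H]1C[C@H]2C(C)(O)O1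
F6 | step 13 | B/C/D enone ester 12α,13-diol | C=C1C[C@]23C[C@@]1(O)[C@@H](O)C[C@H]2C(=O)C=C3C(=O)OCC[Si](C)(C)C
F7 | step 13 | 12-O-TBS ether of F6 | C=C1C[C@]23C[C@@]1(O)[C@@H](O[Si](C)(C)C(C)(C)C)C[C@H]2C(=O)C=C3C(=O)OCC[Si](C)(C)C
F8 | step 17 | 3-ketone of 26 | C=C1C[C@]23C[C@@]1(O[Si](CC)(CC)CC)[C@@H](O[Si](C)(C)C(C)(C)C)C[C@H]2[C@@]12CCC(=O)[C@@](C)(C(=O)O1)[C@H]2[C@@H]3C(=O)OCC[Si](C)(C)C
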